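**Retrosynthetic overview**
- The target is 15-acetoxylabda-8,13E-dien-19-oic acid (4S,5R,10S). Ring B (C5–C10) has C9 between the methyl-bearing C8 and C10, with C6 opposite C9, which is the pattern of quinone 1. Ring B is therefore bought, and ring A (C1–C4) is closed on its C5=C10 alkene with diene 2 to give adduct 3.
- C11–C12: C11 allylic bromide plus a C12–C16 allylic sulfone made from prenyl acetate. C9–C11: carbonylation of the C8=C9 enol triflate.
- C4–C19: Wittig–Still [2,3] shift from a 6β-oxygen across C4=C5 (sets C4); hydrogenation of C5=C6 then sets C5.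
- C1–C10 and C4–C5: catalytic enantioselective Diels–Alder reaction (sets C10).
- Ring order: ring B is present in 1, ring A is formed in step 1, and no further ring is made.

Key step: step 1

Conventions: atom numbers are labdane numbers (C1–C10 decalin, C11–C16 side chain, C17 on C8, C18 α and C19 β on C4, C20 on C10; β is the face of C20). The centres C8 and C9 in 6–14 and C12 in 27 are not controlled, are removed later and are left open in the SMILES.

Assumption: the (R)-configured catalyst is taken, by the accepted model for quinone dienophiles, to give the 10S adduct; the catalyst from (S)-proline is equally accessible and would be used if the sense proved opposite.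

**Step 1**
Reactants: 1 2,6-dimethyl-1,4-benzoquinone; 2 (E)-penta-1,3-diene
Product: 3 (4aR,5R,8aS)-2,5,8a-trimethyl-4a,5,8,8a-tetrahydronaphthalene-1,4-dione (cis-fused endo adduct; H4, H5 and C20 all β)
Conditions: (R)-3,3-diphenyl-1-(2-methylphenyl)tetrahydro-1H,3H-pyrrolo[1,2-c][1,3,2]oxazaborole (20 mol %), HN(SO2CF3)2 (20 mol %), 2 (3 equiv), CH2Cl2, −78 °C
Reagents that add atoms: none
Why: The protonated oxazaborolidine binds the C6 carbonyl of 1 (flanked by C–H, so more basic and less hindered than the C9 carbonyl), and the reaction is a Lewis-acid-activated, concerted but asynchronous [4+2] cycloaddition of the known type: oxazaborolidinium-catalysed Diels–Alder reactions of substituted 1,4-benzoquinones with 1-substituted butadienes. Ring A closes by intermolecular cycloaddition across the C5=C10 alkene: the unsubstituted diene terminus (C1, larger HOMO coefficient) bonds to C10, the carbon β to the bound carbonyl, and the methyl-bearing terminus (C4) bonds to C5. C10 is set by the catalyst, whose aryl groups screen one face of the bound C5=C10 alkene so that the diene adds to the other; C5 follows from suprafacial addition (cis fusion) and C4 from the endo transition state with the E diene. The step needs only regioselectivity and enantioface selectivity, and both follow from coordination at O6; the two alkenes of 1 are equivalent by symmetry, and endo/exo and the C4 and C5 configurations do not matter because both centres are made planar in step 2.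

**Step 2**
Reactants: 3 Diels–Alder adduct
Product: 5 (8aS)-2,5,8a-trimethyl-8,8a-dihydronaphthalene-1,4-dione, via trimethylsilyl dienol ether 4 (not isolated)
Conditions: Me3SiOTf, Et3N, CH2Cl2, 0 °C; then Pd(OAc)2 (1.05 equiv), MeCN, rt
Reagents that add atoms: none
Why: Saegusa–Ito oxidation: C5–H is the only enolisable α-hydrogen (C10 is quaternary, C7 is vinylic), so the C5=C6 silyl dienol ether forms alone, and its palladium enolate loses the C4 hydrogen (the only β-hydrogen; C- and O-bound enolates interconvert, so the face syn to H4 is reached) to give C4=C5, which makes C4 and C5 planar.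

**Step 3**
Reactants: 5 trienedione
Product: 6 (8aS)-2,5,8a-trimethyl-2,3,8,8a-tetrahydronaphthalene-1,4-dione (epimers at labdane C8)
Conditions: Zn dust, AcOH, rt
Reagents that add atoms: none
Why: Zinc in acetic acid reduces only the doubly activated ene-1,4-dione alkene C7=C8 (two-electron reduction to the bis-enol, then ketonisation), the standard reduction of quinone Diels–Alder adducts, and leaves the C4=C5/C2=C3 dienone; with C7 saturated the later [2,3] shift has a single allylic terminus (C4), and C8 is made trigonal again in step 10.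

**Step 4**
Reactants: 6 dienedione
Product: 7 (4R,8aS)-2,5,8a-trimethyl-1,2,3,4,8,8a-hexahydronaphthalene-1,4-diol (labdane 6β-ol; epimers at C8 and C9)
Conditions: i-Bu2AlH (3.5 equiv), CH2Cl2, −78 → 0 °C; aq. KNaC4H4O6
Reagents that add atoms: none
Why: 1,2-Reduction of both ketones by the aluminium hydride: at C6 the hydride arrives on the α face, anti to the syn-axial C20 methyl (the usual course for 6-oxo steroids), which gives the pseudoaxial 6β allylic alcohol cis to C20; the C9 carbinol centre is not controlled and is oxidised again in step 8.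

**Step 5**
Reactants: 7 diol
Product: 9 6β-O-[(tributylstannyl)methyl] ether of 7 (9-OH free), via potassium 6-alkoxide 8 (not isolated)
Conditions: KH (1.05 equiv), 18-crown-6 (cat.), THF, 0 °C; then Bu3SnCH2I, 0 °C → rt
Reagents that add atoms: tributyl(iodomethyl)stannane CCCC[Sn](CCCC)(CCCC)CI
Why: Williamson etherification: with one equivalent of base only the allylic, more acidic and more accessible 6-hydroxyl (between C7H2 and sp2 C5) is alkylated, while the 9-hydroxyl, between the quaternary C10 and the methyl-bearing C8, should stay free.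

**Step 6**
Reactants: 9 stannylmethyl ether
Product: 11 (5S,8aS)-5-(hydroxymethyl)-2,5,8a-trimethyl-1,2,3,5,8,8a-hexahydronaphthalen-1-ol (C19 CH2OH β and C18 α on C4; C5=C6; C2=C3; 9-OH), via dilithiated lithiomethyl ether 10 (not isolated)
Conditions: n-BuLi (2.5 equiv), THF, −78 → −20 °C; H2O
Reagents that add atoms: none
Why: Wittig–Still rearrangement: the first equivalent of base only forms the 9-alkoxide, tin–lithium exchange then gives the α-alkoxymethyllithium, and its suprafacial [2,3]-sigmatropic shift across C6–C5=C4 (five-membered envelope fused to both rings) delivers C19 from the pseudoaxial 6β-oxygen to the β face of C4, cis to C20, while the alkene moves to C5=C6.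

**Step 7**
Reactants: 11 diol
Product: 12 19-O-(tert-butyldimethylsilyl) ether of 11
Conditions: t-BuMe2SiCl (1.1 equiv), imidazole, CH2Cl2, 0 °C
Reagents that add atoms: tert-butyldimethylsilyl chloride CC(C)(C)[Si](C)(C)Cl
Why: Silylation of the primary 19-hydroxyl is much faster than that of the secondary 9-hydroxyl next to the quaternary C10, and the bulky silyl ether adds to the shielding of the β face for step 9.

**Step 8**
Reactants: 12 silyl ether
Product: 13 9-ketone of 12 (19-silyloxy-11,12,13,14,15,16-hexanorlabda-2,5-dien-9-one; C8 epimers)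
Conditions: Dess–Martin periodinane, CH2Cl2, rt
Reagents that add atoms: none
Why: Dess–Martin oxidation of the secondary 9-alcohol converges the C9 epimers to one ketone, and the β,γ-alkene C5=C6 cannot move into conjugation because C10 is quaternary.

**Step 9**
Reactants: 13 dienone
Product: 14 19-(tert-butyldimethylsilyloxy)-11,12,13,14,15,16-hexanorlabdan-9-one (5α-H trans-decalin; C8 epimers)
Conditions: H2 (4 bar), Pd/C (10 %), EtOAc, rt
Reagents that add atoms: none
Why: Heterogeneous hydrogenation saturates C2=C3 and the trisubstituted C5=C6; the β face of C5=C6 is covered by the axial C20 methyl and the axial CH2OSi group on C4, so hydrogen should reach C5 from the α face and give the trans-decalin, as in hydrogenations of 4,4-disubstituted 10-methyl-5-octalins.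

**Step 10**
Reactants: 14 decalone
Product: 16 19-(tert-butyldimethylsilyloxy)-11,12,13,14,15,16-hexanorlabd-8-en-9-yl trifluoromethanesulfonate, via potassium enolate 15 (not isolated)
Conditions: KN(SiMe3)2 (1.3 equiv), THF, −78 → 0 °C; then PhN(SO2CF3)2, −78 °C → rt
Reagents that add atoms: N-phenylbis(trifluoromethanesulfonimide) O=S(=O)(N(c1ccccc1)S(=O)(=O)C(F)(F)F)C(F)(F)F
Why: Only C8–H can be removed (C10 is quaternary), so the enolate is the C8=C9 regioisomer alone and O-sulfonylation gives the tetrasubstituted enol triflate, which also erases the C8 stereocentre.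

**Step 11**
Reactants: 16 enol triflate
Product: 17 methyl 19-(tert-butyldimethylsilyloxy)-12,13,14,15,16-pentanorlabd-8-en-11-oate
Conditions: Pd(OAc)2 (10 mol %), PPh3 (20 mol %), CO (1 atm), MeOH, Et3N, DMF, 60 °C
Reagents that add atoms: carbon monoxide [C-]#[O+]; methanol CO
Why: Palladium-catalysed methoxycarbonylation of a vinyl triflate (oxidative addition to zerovalent palladium, CO insertion, methanolysis of the acyl complex) attaches C11 to C9, and CO is small enough to insert next to the quaternary C10.

**Step 12**
Reactants: 17 methyl ester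
Product: 18 19-(tert-butyldimethylsilyloxy)-12,13,14,15,16-pentanorlabd-8-en-11-ol
Conditions: i-Bu2AlH (2.5 equiv), CH2Cl2, −78 °C; aq. KNaC4H4O6
Reagents that add atoms: none
Why: 1,2-Reduction of the conjugated ester to the allylic alcohol by the aluminium hydride; the silyl ether and the tetrasubstituted alkene are inert.

**Step 13**
Reactants: 18 allylic alcohol
Product: 19 11-bromo-19-(tert-butyldimethylsilyloxy)-12,13,14,15,16-pentanorlabd-8-ene (used at once)
Conditions: CBr4, PPh3, CH2Cl2, 0 °C
Reagents that add atoms: carbon tetrabromide BrC(Br)(Br)Br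
Why: Appel reaction: SN2 displacement of the oxyphosphonium group at the primary allylic C11 under neutral conditions keeps the silyl ether and the position of C8=C9.

**Step 14**
Reactants: 20 3-methylbut-2-en-1-yl acetate (prenyl acetate)
Product: 21 (E)-4-hydroxy-3-methylbut-2-en-1-yl acetate
Conditions: SeO2 (0.2 equiv), t-BuOOH, CH2Cl2, rt
Reagents that add atoms: tert-butyl hydroperoxide CC(C)(C)OO; selenium dioxide O=[Se]=O (catalytic oxygen carrier)
Why: Selenium dioxide allylic oxidation (ene reaction, then [2,3] shift of the allylseleninic acid) attacks the methyl group trans to the CH2OAc chain, which gives the (E)-allylic alcohol and so fixes the C13=C14 geometry.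

**Step 15**
Reactants: 21 hydroxy acetate
Product: 22 (E)-4-bromo-3-methylbut-2-en-1-yl acetate
Conditions: CBr4, PPh3, CH2Cl2, 0 °C
Reagents that add atoms: carbon tetrabromide BrC(Br)(Br)Br
Why: Appel reaction at a primary allylic alcohol; SN2 displacement keeps the alkene position and geometry.

**Step 16**
Reactants: 22 bromo acetate
Product: 23 (E)-3-methyl-4-(phenylsulfonyl)but-2-en-1-yl acetate
Conditions: PhSO2Na, DMF, rt
Reagents that add atoms: sodium benzenesulfinate [Na+].[O-]S(=O)c1ccccc1
Why: SN2 S-alkylation of the sulfinate by the primary allylic bromide gives the allylic sulfone.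

**Step 17**
Reactants: 23 sulfone acetate
Product: 24 (E)-3-methyl-4-(phenylsulfonyl)but-2-en-1-ol
Conditions: K2CO3 (cat.), MeOH, rt
Reagents that add atoms: none
Why: Base-catalysed transesterification removes the acetate, which would not survive the organolithium base of step 19.

**Step 18**
Reactants: 24 sulfone alcohol
Product: 25 (E)-tert-butyldimethyl{[3-methyl-4-(phenylsulfonyl)but-2-en-1-yl]oxy}silane
Conditions: t-BuMe2SiCl, imidazole, CH2Cl2, rt
Reagents that add atoms: tert-butyldimethylsilyl chloride CC(C)(C)[Si](C)(C)Cl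
Why: Standard silylation of a primary allylic alcohol gives a base-stable C15 ether.

**Step 19**
Reactants: 25 silyloxy sulfone; 19 allylic bromide
Product: 27 15,19-bis(tert-butyldimethylsilyloxy)-12-(phenylsulfonyl)labda-8,13E-diene (C12 epimers), via lithiated sulfone 26 (not isolated)
Conditions: 25 (1.2 equiv), n-BuLi, THF, −78 °C; then 19, −78 → −20 °C; H2O
Reagents that add atoms: none
Why: α-Alkylation of the allylic sulfonyl carbanion by the primary allylic bromide (SN2) forms C11–C12 with C13=C14 unchanged, and the C12 stereocentre is removed in step 20.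

**Step 20**
Reactants: 27 coupled sulfone
Product: 28 15,19-bis(tert-butyldimethylsilyloxy)labda-8,13E-diene
Conditions: PdCl2(dppp) (5 mol %), LiBHEt3 (2.5 equiv), THF, 0 °C
Reagents that add atoms: none
Why: Palladium-catalysed reductive desulfonylation of an allylic sulfone: zerovalent palladium (formed from the divalent precatalyst by the hydride) ionises the C12–S bond and hydride is transferred within the π-allyl complex to C12, which keeps C13=C14 in place and E; C8=C9 is not allylic to the sulfone.

**Step 21**
Reactants: 28 bis-silyl ether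
Product: 29 labda-8,13E-diene-15,19-diol
Conditions: Bu4NF, THF, rt → 50 °C
Reagents that add atoms: none
Why: Fluoride cleaves both silyl ethers; warming is allowed for the hindered neopentyl 19-ether.

**Step 22**
Reactants: 29 diol
Product: 30 19-hydroxylabda-8,13E-dien-15-yl acetate
Conditions: Ac2O (1.1 equiv), pyridine, CH2Cl2, 0 °C
Reagents that add atoms: acetic anhydride CC(=O)OC(C)=O
Why: Acetylation without an acyl-transfer catalyst takes the unhindered primary allylic 15-hydroxyl, while the neopentyl axial 19-hydroxyl (1,3-diaxial to C20) should react far more slowly.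

**Step 23**
Reactants: 30 hydroxy acetate
Product: 31 19-oxolabda-8,13E-dien-15-yl acetate
Conditions: Dess–Martin periodinane, CH2Cl2, rt
Reagents that add atoms: none
Why: Dess–Martin oxidation of the primary alcohol stops at the aldehyde and tolerates the acetate and both alkenes.

**Step 24**
Reactants: 31 aldehyde
Product: 32 15-acetoxylabda-8,13E-dien-19-oic acid (target)
Conditions: NaClO2, NaH2PO4, 2-methylbut-2-ene, t-BuOH/H2O, rt
Reagents that add atoms: sodium chlorite [Na+].[O-]Cl=O
Why: Pinnick oxidation converts the hindered aldehyde into the acid under buffered conditions, with the alkene scavenger protecting C8=C9 and C13=C14 from hypochlorous acid and the acetate left intact.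

**Compound list**
1 | 2,6-dimethyl-1,4-benzoquinone | CC1=CC(=O)C=C(C)C1=O | starting material
2 | (E)-penta-1,3-diene | C/C=C/C=C | starting material
3 | (4aR,5R,8aS)-2,5,8a-trimethyl-4a,5,8,8a-tetrahydronaphthalene-1,4-dione | CC1=CC(=O)[C@@H]2[C@H](C)C=CC[C@]2(C)C1=O | intermediate
4 | (5R,8aS)-2,5,8a-trimethyl-4-(trimethylsilyloxy)-8,8a-dihydronaphthalen-1(5H)-one | CC1=CC(O[Si](C)(C)C)=C2[C@H](C)C=CC[C@]2(C)C1=O | intermediate (not isolated)
5 | (8aS)-2,5,8a-trimethyl-8,8a-dihydronaphthalene-1,4-dione | CC1=CC(=O)C2=C(C)C=CC[C@]2(C)C1=O | intermediate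
6 | (8aS)-2,5,8a-trimethyl-2,3,8,8a-tetrahydronaphthalene-1,4-dione, C8 epimers | CC1CC(=O)C2=C(C)C=CC[C@]2(C)C1=O | intermediate
7 | (4R,8aS)-2,5,8a-trimethyl-1,2,3,4,8,8a-hexahydronaphthalene-1,4-diol (6β-ol; C8, C9 epimers) | CC1C[C@@H](O)C2=C(C)C=CC[C@]2(C)C1O | intermediate
8 | potassium 6-alkoxide of 7 | CC1C[C@@H]([O-])C2=C(C)C=CC[C@]2(C)C1O.[K+] | intermediate (not isolated)
9 | 6β-O-[(tributylstannyl)methyl] ether of 7 | CC1C[C@@H](OC[Sn](CCCC)(CCCC)CCCC)C2=C(C)C=CC[C@]2(C)C1O | intermediate
10 | 6β-O-(lithiomethyl) ether, 9-lithium alkoxide | CC1C[C@@H](OC[Li])C2=C(C)C=CC[C@]2(C)C1O[Li] | intermediate (not isolated)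
11 | (5S,8aS)-5-(hydroxymethyl)-2,5,8a-trimethyl-1,2,3,5,8,8a-hexahydronaphthalen-1-ol (C19 β) | CC1CC=C2[C@@](C)(CO)C=CC[C@]2(C)C1O | intermediate
12 | 19-O-(tert-butyldimethylsilyl) ether of 11 | CC1CC=C2[C@@](C)(CO[Si](C)(C)C(C)(C)C)C=CC[C@]2(C)C1O | intermediate
13 | 19-(tert-butyldimethylsilyloxy)-11,12,13,14,15,16-hexanorlabda-2,5-dien-9-one | CC1CC=C2[C@@](C)(CO[Si](C)(C)C(C)(C)C)C=CC[C@]2(C)C1=O | intermediate
14 | 19-(tert-butyldimethylsilyloxy)-11,12,13,14,15,16-hexanorlabdan-9-one (5α-H) | CC1CC[C@H]2[C@@](C)(CO[Si](C)(C)C(C)(C)C)CCC[C@]2(C)C1=O | intermediate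
15 | potassium C8=C9 enolate of 14 | [K+].[O-]C1=C(C)CC[C@H]2[C@@](C)(CO[Si](C)(C)C(C)(C)C)CCC[C@]12C | intermediate (not isolated)
16 | 19-(tert-butyldimethylsilyloxy)-11,12,13,14,15,16-hexanorlabd-8-en-9-yl trifluoromethanesulfonate | O=S(=O)(OC1=C(C)CC[C@H]2[C@@](C)(CO[Si](C)(C)C(C)(C)C)CCC[C@]12C)C(F)(F)F | intermediate
17 | methyl 19-(tert-butyldimethylsilyloxy)-12,13,14,15,16-pentanorlabd-8-en-11-oate | COC(=O)C1=C(C)CC[C@H]2[C@@](C)(CO[Si](C)(C)C(C)(C)C)CCC[C@]12C | intermediate
18 | 19-(tert-butyldimethylsilyloxy)-12,13,14,15,16-pentanorlabd-8-en-11-ol | OCC1=C(C)CC[C@H]2[C@@](C)(CO[Si](C)(C)C(C)(C)C)CCC[C@]12C | intermediate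
19 | 11-bromo-19-(tert-butyldimethylsilyloxy)-12,13,14,15,16-pentanorlabd-8-ene | BrCC1=C(C)CC[C@H]2[C@@](C)(CO[Si](C)(C)C(C)(C)C)CCC[C@]12C | intermediate
20 | 3-methylbut-2-en-1-yl acetate (prenyl acetate) | CC(=O)OCC=C(C)C | starting material
21 | (E)-4-hydroxy-3-methylbut-2-en-1-yl acetate | CC(=O)OC/C=C(\C)CO | intermediate
22 | (E)-4-bromo-3-methylbut-2-en-1-yl acetate | CC(=O)OC/C=C(\C)CBr | intermediate
23 | (E)-3-methyl-4-(phenylsulfonyl)but-2-en-1-yl acetate | CC(=O)OC/C=C(\C)CS(=O)(=O)c1ccccc1 | intermediate
24 | (E)-3-methyl-4-(phenylsulfonyl)but-2-en-1-ol | OC/C=C(\C)CS(=O)(=O)c1ccccc1 | intermediate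
25 | (E)-tert-butyldimethyl{[3-methyl-4-(phenylsulfonyl)but-2-en-1-yl]oxy}silane | CC(C)(C)[Si](C)(C)OC/C=C(\C)CS(=O)(=O)c1ccccc1 | intermediate
26 | α-lithio derivative of 25 | CC(C)(C)[Si](C)(C)OC/C=C(\C)C([Li])S(=O)(=O)c1ccccc1 | intermediate (not isolated)
27 | 15,19-bis(tert-butyldimethylsilyloxy)-12-(phenylsulfonyl)labda-8,13E-diene, C12 epimers | CC(C)(C)[Si](C)(C)OC/C=C(\C)C(CC1=C(C)CC[C@H]2[C@@](C)(CO[Si](C)(C)C(C)(C)C)CCC[C@]12C)S(=O)(=O)c1ccccc1 | intermediate
28 | 15,19-bis(tert-butyldimethylsilyloxy)labda-8,13E-diene | CC(C)(C)[Si](C)(C)OC/C=C(\C)CCC1=C(C)CC[C@H]2[C@@](C)(CO[Si](C)(C)C(C)(C)C)CCC[C@]12C | intermediate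
29 | labda-8,13E-diene-15,19-diol | OC/C=C(\C)CCC1=C(C)CC[C@H]2[C@@](C)(CO)CCC[C@]12C | intermediate
30 | 19-hydroxylabda-8,13E-dien-15-yl acetate | CC(=O)OC/C=C(\C)CCC1=C(C)CC[C@H]2[C@@](C)(CO)CCC[C@]12C | intermediate
31 | 19-oxolabda-8,13E-dien-15-yl acetate | CC(=O)OC/C=C(\C)CCC1=C(C)CC[C@H]2[C@@](C)(C=O)CCC[C@]12C | intermediate
32 | 15-acetoxylabda-8,13E-dien-19-oic acid | CC(=O)OC/C=C(\C)CCC1=C(C)CC[C@H]2[C@@](C)(C(=O)O)CCC[C@]12C | target

**Step count**
Total: 24 steps. Longest linear sequence: 19 steps (steps 1–13, then 19–24); the sulfone is made in steps 14–18.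

**Three steps most likely to fail**

Step 1. Addition to the trisubstituted C5=C10 alkene may be slow at low temperature, or the catalyst may discriminate the regiochemistry or the alkene face incompletely, which would give material of low optical purity. Fallback: setting out from 1 and 2, the cycloaddition is run with BF3·OEt2 (cat.) in CH2Cl2 at −20 °C. The boron trifluoride binds the same C6 carbonyl, so the same regioisomer is expected as the racemic cis adduct F1. The step-2 procedure then leads through the racemic silyl dienol ether F2 to the racemic trienedione F3, which has C10 as its only stereocentre. Its enantiomers are separated by preparative chromatography on a chiral stationary phase; the (S)-enantiomer is 5, where the route is rejoined.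

Step 6. A [1,2]-shift or simple protonation of the carbanion may compete with the [2,3] shift onto the fully substituted C4, which is 1,3-diaxial to C20. Fallback: setting out from diol 7 (step 5 is not needed), heating with N,N-dimethylformamide dimethyl acetal in xylene at 140 °C converts the 6β-allylic alcohol into its allyloxy(dimethylamino)carbene. The known thermal [2,3]-sigmatropic rearrangement of such carbenes transfers the carbamoyl carbon from O6 to the β face of C4 and gives the 19-(N,N-dimethylamide) F4; the non-allylic 9-hydroxyl only forms an acetal that is lost on work-up. Reduction of the tertiary amide with LiBHEt3 in THF gives the primary alcohol, which is 11.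

Step 9. The alkene between two quaternary carbons may be reduced slowly or incompletely, or some hydrogen may be delivered to the β face and give the cis-decalin. Fallback: setting out from 13, H2 (1 atm) over Pd/C reduces only C2=C3 and gives the mono-alkene F5. Hydrogen-atom-transfer hydrogenation then follows with Mn(dpm)3 (tris(2,2,6,6-tetramethylheptane-3,5-dionato)manganese, trivalent manganese, cat.), PhSiH3 and t-BuOOH in i-PrOH. It places hydrogen on C6 and forms the tertiary C5 radical, which is reduced from the α face under thermodynamic control to the trans-decalin 14.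

**Further compounds**
F1 | step 1 | racemic 3 | CC1=CC(=O)[C@@H]2[C@H](C)C=CC[C@]2(C)C1=O.CC1=CC(=O)[C@H]2[C@@H](C)C=CC[C@@]2(C)C1=O
F2 | step 1 | racemic 4 | CC1=CC(O[Si](C)(C)C)=C2[C@H](C)C=CC[C@]2(C)C1=O.CC1=CC(O[Si](C)(C)C)=C2[C@@H](C)C=CC[C@@]2(C)C1=O
F3 | step 1 | racemic 5 | CC1=CC(=O)C2=C(C)C=CC[C@]2(C)C1=O.CC1=CC(=O)C2=C(C)C=CC[C@@]2(C)C1=O
F4 | step 6 | 9-hydroxy-N,N-dimethyl-11,12,13,14,15,16-hexanorlabda-2,5-dien-19-amide | CC1CC=C2[C@@](C)(C(=O)N(C)C)C=CC[C@]2(C)C1O
F5 | step 9 | 19-(tert-butyldimethylsilyloxy)-11,12,13,14,15,16-hexanorlabd-5-en-9-one | CC1CC=C2[C@@](C)(CO[Si](C)(C)C(C)(C)C)CCC[C@]2(C)C1=O
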